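The plan cuts the pyranone ring of the 3-arylcoumarin at four bonds: O1–C8a, C4–C4a, C3–C4 and O1–C2. In one operation an aryne spanning C4a–C8a of ring A inserts into the C=O bond of DMF. The enolate of the ring B arylacetate then supplies C2 and C3 and closes the lactone. The step exploits the methoxyl on C5, the ring A carbon next to C4a. It polarises the C4a–C8a triple bond so that oxygen enters at the remote C8a and carbon at C4a. The precursors are an ortho-silylaryl triflate, with O7 masked as a fluoride-stable tert-butyl ether, and methyl (5-methoxy-2,2-dimethylchroman-6-yl)acetate.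

Key step: step 10

Numbering: coumarin O1, C2–C8a (benzo ring A); chroman O1', C2'–C8a' (benzo ring B); the halves are joined C3–C6'.

Mapping of 9 onto ring A:
- the triflate-bearing carbon becomes C8a
- the silyl-bearing carbon becomes C4a
- the methoxyl-bearing carbon becomes C5
- the tert-butoxy carbon, para to silicon, becomes C7

Remark on the chemistry: the target has no stereocentre. The stereo-elements of 12, 16, 19 and 22 are transient and are erased within the route. Compounds 1, 10, 11 and 18 and all reagents named in the Conditions lines are assumed to be purchasable.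

Step 1
Reactants: 1 5-methoxyresorcinol
Product: 2 3-tert-butoxy-5-methoxyphenol
Conditions: Me2NCH(Ot-Bu)2 (1.5 equiv, slow addition), toluene–1,4-dioxane, 80 °C
Reagents that add atoms: N,N-dimethylformamide di-tert-butyl acetal, CN(C)C(OC(C)(C)C)OC(C)(C)C
Why: Amide-acetal O-alkylation of a phenol runs under essentially neutral conditions, which spares the very electron-rich ring from Friedel–Crafts C-alkylation, while a limited reagent charge and the large polarity gaps between diol, mono-ether and bis-ether make the statistical desymmetrisation of the two equivalent hydroxyls practical.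

Step 2
Reactants: 2 3-tert-butoxy-5-methoxyphenol
Product: 3 3-tert-butoxy-5-methoxyphenyl isopropylcarbamate
Conditions: i-PrNCO, Et3N (cat.), CH2Cl2, rt
Reagents that add atoms: isopropyl isocyanate, CC(C)N=C=O
Why: Base-catalysed addition of a phenol to an isocyanate (carbamoylation) is clean, and the secondary carbamate is chosen because it becomes a strong directing group once N-silylated and can later be removed by mild amine-induced E1cB cleavage.

Step 3
Reactants: 3 3-tert-butoxy-5-methoxyphenyl isopropylcarbamate
Product: 7 5-tert-butoxy-3-methoxy-2-(trimethylsilyl)phenyl isopropylcarbamate, via N-silyl carbamate 4 (not isolated), via aryllithium 5 (not isolated), via C-silyl N-silyl carbamate 6 (not isolated)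
Conditions: TBSOTf, TMEDA, Et2O, 0 °C → rt; n-BuLi (2 equiv), TMEDA, −78 °C; Me3SiCl, −78 °C → rt; aq. citric acid
Reagents that add atoms: chlorotrimethylsilane, C[Si](C)(C)Cl
Why: In this directed ortho-metalation, transient N-silylation masks the N–H and the carbamate delivers n-BuLi to the C–H flanked by carbamate and methoxyl, where two directing groups cooperate, rather than to the two positions shielded by the bulky tert-butoxy group, after which Me3SiCl traps 5 at low temperature before any anionic ortho-Fries shift and the mild acid wash hydrolyses only the N–Si bond.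

Step 4
Reactants: 7 5-tert-butoxy-3-methoxy-2-(trimethylsilyl)phenyl isopropylcarbamate
Product: 9 5-tert-butoxy-3-methoxy-2-(trimethylsilyl)phenyl trifluoromethanesulfonate, via silylphenol 8 (not isolated)
Conditions: Et2NH, DBU, MeCN, 40 °C; then PhNTf2, rt
Reagents that add atoms: N-phenylbis(trifluoromethanesulfonimide), O=S(=O)(N(c1ccccc1)S(=O)(=O)C(F)(F)F)C(F)(F)F
Why: DBU triggers E1cB loss of isopropyl isocyanate from the carbamate, Et2NH scavenges it as a urea, and the phenoxide of 8 is O-sulfonylated in the same flask by the mild triflyl donor, conditions that attack neither the aryl–silicon bond nor the tert-butyl ether.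

Step 5
Reactants: 10 2,4-dihydroxybenzaldehyde, 11 3-methylbut-2-enal (prenal)
Product: 13 5-hydroxy-2,2-dimethyl-2H-chromene-6-carbaldehyde, via dienone 12 (not isolated)
Conditions: Ca(OH)2, MeOH, rt
Reagents that add atoms: none
Why: In this domino aldol-type condensation/oxa-6π electrocyclisation the phenoxide attacks prenal through the carbon between the two oxygens, loss of water gives dienone 12, and ring closure uses the oxygen para to the formyl group because the ortho hydroxyl is locked in a chelate with the aldehyde, which leads to the angular 5-hydroxy-6-formyl chromene.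

Step 6
Reactants: 13 5-hydroxy-2,2-dimethyl-2H-chromene-6-carbaldehyde
Product: 14 5-methoxy-2,2-dimethyl-2H-chromene-6-carbaldehyde
Conditions: MeI, K2CO3, acetone, reflux
Reagents that add atoms: iodomethane, CI
Why: Williamson etherification with excess base and alkylating agent overcomes the intramolecular hydrogen bond of the ortho-hydroxy aldehyde and methylates the only free hydroxyl.

Step 7
Reactants: 14 5-methoxy-2,2-dimethyl-2H-chromene-6-carbaldehyde
Product: 15 5-methoxy-2,2-dimethylchroman-6-carbaldehyde
Conditions: H2 (1 atm), 10% Pd/C, EtOAc, rt, stopped after one equivalent of H2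
Reagents that add atoms: none
Why: Heterogeneous catalytic hydrogenation saturates the styrene-like C3'=C4' bond much faster than it touches the electron-rich aromatic aldehyde in a neutral aprotic solvent.

Step 8
Reactants: 15 5-methoxy-2,2-dimethylchroman-6-carbaldehyde
Product: 16 (E)-5-methoxy-2,2-dimethyl-6-[2-(methylsulfinyl)-2-(methylthio)vinyl]chroman (racemic at sulfur)
Conditions: MeS(O)CH2SMe, BnNMe3OH (40% in MeOH, cat.), THF, reflux
Reagents that add atoms: methyl methylthiomethyl sulfoxide, CSCS(C)=O
Why: Knoevenagel-type condensation of the aldehyde with the doubly sulfur-stabilised carbanion gives a ketene dithioacetal S-oxide, a masked arylacetic acid at the correct oxidation level whose alkene geometry and sulfur configuration do not matter because both vanish in step 9.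

Step 9
Reactants: 16 (E)-5-methoxy-2,2-dimethyl-6-[2-(methylsulfinyl)-2-(methylthio)vinyl]chroman
Product: 17 methyl 2-(5-methoxy-2,2-dimethylchroman-6-yl)acetate
Conditions: HCl (3 M in MeOH), rt → 50 °C
Reagents that add atoms: methanol, CO
Why: Acid-promoted methanolysis of the ketene dithioacetal S-oxide (protonation at the benzylic carbon, addition of methanol, Pummerer-like departure of both sulfur groups) delivers the methyl arylacetate directly, and the chroman and aryl methyl ethers tolerate methanolic HCl.

Step 10
Reactants: 17 methyl 2-(5-methoxy-2,2-dimethylchroman-6-yl)acetate, 9 5-tert-butoxy-3-methoxy-2-(trimethylsilyl)phenyl trifluoromethanesulfonate, 18 N,N-dimethylformamide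
Product: 23 7-tert-butoxy-5-methoxy-3-(5-methoxy-2,2-dimethylchroman-6-yl)-2H-chromen-2-one, via lithium enolate 19 (not isolated), via aryne 20 (not isolated), via iminium phenolate 21 (not isolated), via amino ester adduct 22 (not isolated)
Conditions: 17, LiN(SiMe3)2, THF, −78 °C; transfer into CsF (5 equiv), DMF, 0 °C; 9 (1.5 equiv) in DMF added over 2 h, 0 °C → rt
Reagents that add atoms: none
Why: Fluoride removes the silyl group of 9 and triflate departs to give aryne 20, the carbonyl oxygen of the solvent DMF bonds to C8a, the aryl anion at C4a collapses on the iminium carbon, and the strained four-membered adduct opens to the ortho-quinone methide aminal 21. Enolate 19 adds to C4 of 21 in a Mannich-type step (C3–C4) to give 22, whose phenolate attacks the ester carbonyl in a 6-exo-trig acyl substitution (O1–C2, loss of methoxide), and E1cB loss of dimethylamine installs C3=C4. The closest known chemistry is the three-component coupling of ortho-silylaryl triflate arynes, DMF and malonate, active-methylene or ester-enolate carbanions to give coumarins. No stereocentre remains, because C3 and C4 of 22 both become sp2. The regioselectivity needed is oxygen at C8a and not at C4a, and the sigma-withdrawing C5 methoxyl secures it by stabilising the charge that builds at the neighbouring C4a and by distorting the aryne so that C8a is the more electrophilic terminus, while the remote C7 tert-butoxy group has no competing influence. The chemoselectivity needed is capture by DMF ahead of direct C-arylation of 19, which rests on the very large molar excess of solvent, high dilution of the enolate and slow addition of 9, the extra 9 covering what liberated dimethylamine and methoxide consume.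

Step 11
Reactants: 23 7-tert-butoxy-5-methoxy-3-(5-methoxy-2,2-dimethylchroman-6-yl)-2H-chromen-2-one
Product: 24 7-hydroxy-5-methoxy-3-(5-methoxy-2,2-dimethylchroman-6-yl)-2H-chromen-2-one (CNP0139207.0)
Conditions: CF3CO2H, CH2Cl2, 0 °C → rt
Reagents that add atoms: none
Why: Acidolysis of the aryl tert-butyl ether proceeds by protonation and E1 loss of the tert-butyl cation as isobutene, a pathway closed to the methyl ethers and the lactone, while any ionisation of the chroman C2'–O1' bond is reversible and intramolecular reclosure restores that ring.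

Compound list
1 | 5-methoxyresorcinol | COc1cc(O)cc(O)c1 | starting material
2 | 3-tert-butoxy-5-methoxyphenol | COc1cc(O)cc(OC(C)(C)C)c1 | intermediate
3 | 3-tert-butoxy-5-methoxyphenyl isopropylcarbamate | COc1cc(OC(=O)NC(C)C)cc(OC(C)(C)C)c1 | intermediate
4 | 3-tert-butoxy-5-methoxyphenyl N-(tert-butyldimethylsilyl)-N-isopropylcarbamate | COc1cc(OC(=O)N(C(C)C)[Si](C)(C)C(C)(C)C)cc(OC(C)(C)C)c1 | intermediate
5 | 5-tert-butoxy-2-lithio-3-methoxyphenyl N-(tert-butyldimethylsilyl)-N-isopropylcarbamate | COc1cc(OC(C)(C)C)cc(OC(=O)N(C(C)C)[Si](C)(C)C(C)(C)C)c1[Li] | intermediate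
6 | 5-tert-butoxy-3-methoxy-2-(trimethylsilyl)phenyl N-(tert-butyldimethylsilyl)-N-isopropylcarbamate | COc1cc(OC(C)(C)C)cc(OC(=O)N(C(C)C)[Si](C)(C)C(C)(C)C)c1[Si](C)(C)C | intermediate
7 | 5-tert-butoxy-3-methoxy-2-(trimethylsilyl)phenyl isopropylcarbamate | COc1cc(OC(C)(C)C)cc(OC(=O)NC(C)C)c1[Si](C)(C)C | intermediate
8 | 5-tert-butoxy-3-methoxy-2-(trimethylsilyl)phenol | COc1cc(OC(C)(C)C)cc(O)c1[Si](C)(C)C | intermediate
9 | 5-tert-butoxy-3-methoxy-2-(trimethylsilyl)phenyl trifluoromethanesulfonate | COc1cc(OC(C)(C)C)cc(OS(=O)(=O)C(F)(F)F)c1[Si](C)(C)C | intermediate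
10 | 2,4-dihydroxybenzaldehyde | O=Cc1ccc(O)cc1O | starting material
11 | 3-methylbut-2-enal (prenal) | CC(C)=CC=O | starting material
12 | (3Z)-2-hydroxy-3-(3-methylbut-2-en-1-ylidene)-4-oxocyclohexa-1,5-diene-1-carbaldehyde | O=C1C=CC(C=O)=C(O)/C1=C/C=C(C)C | intermediate
13 | 5-hydroxy-2,2-dimethyl-2H-chromene-6-carbaldehyde | CC1(C)C=Cc2c(O1)ccc(C=O)c2O | intermediate
14 | 5-methoxy-2,2-dimethyl-2H-chromene-6-carbaldehyde | CC1(C)C=Cc2c(O1)ccc(C=O)c2OC | intermediate
15 | 5-methoxy-2,2-dimethylchroman-6-carbaldehyde | CC1(C)CCc2c(O1)ccc(C=O)c2OC | intermediate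
16 | (E)-5-methoxy-2,2-dimethyl-6-[2-(methylsulfinyl)-2-(methylthio)vinyl]chroman, racemic at sulfur | CS/C(S(C)=O)=C\c1ccc2OC(C)(C)CCc2c1OC | intermediate
17 | methyl 2-(5-methoxy-2,2-dimethylchroman-6-yl)acetate | COC(=O)Cc1ccc2OC(C)(C)CCc2c1OC | intermediate
18 | N,N-dimethylformamide | CN(C)C=O | starting material
19 | lithium 1-methoxy-2-(5-methoxy-2,2-dimethylchroman-6-yl)ethen-1-olate, enolate geometry undefined and without consequence | [Li]OC(OC)=Cc1ccc2OC(C)(C)CCc2c1OC | intermediate
20 | 5-tert-butoxy-3-methoxy-1,2-didehydrobenzene | COC1=CC(OC(C)(C)C)=CC#C1 | intermediate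
21 | ortho-quinone methide aminal, drawn as 5-tert-butoxy-2-[(dimethyliminio)methyl]-3-methoxyphenolate | C[N+](C)=Cc1c([O-])cc(OC(C)(C)C)cc1OC | intermediate
22 | lithium phenolate of methyl 3-(4-tert-butoxy-2-hydroxy-6-methoxyphenyl)-3-(dimethylamino)-2-(5-methoxy-2,2-dimethylchroman-6-yl)propanoate, racemic mixture of diastereomers | [Li+].[O-]c1cc(OC(C)(C)C)cc(OC)c1C(N(C)C)C(C(=O)OC)c1ccc2OC(C)(C)CCc2c1OC | intermediate
23 | 7-tert-butoxy-5-methoxy-3-(5-methoxy-2,2-dimethylchroman-6-yl)-2H-chromen-2-one | CC(C)(C)Oc1cc(OC)c2cc(-c3ccc4OC(C)(C)CCc4c3OC)c(=O)oc2c1 | intermediate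
24 | 7-hydroxy-5-methoxy-3-(5-methoxy-2,2-dimethylchroman-6-yl)-2H-chromen-2-one | COc1c(-c2cc3c(OC)cc(O)cc3oc2=O)ccc2c1CCC(C)(C)O2 | target

Total step count: 11.
Longest linear sequence: 7 steps (steps 5, 6, 7, 8, 9, 10, 11, from 10 to 24). The ring A branch needs 6 steps (1, 2, 3, 4, 10, 11).

Steps most likely to fail

Step 10.
- Risk: capture of the aryne by the enolate (direct C-arylation) or by liberated dimethylamine may outrun capture by DMF. Sulfonyl transfer from the triflate to the enolate may also consume both partners.
- Fallback: it sets out from 9 and 17 and returns at 23, splitting the union into two known operations.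
- Compound 9 is treated with CsF in DMF (18) in the absence of any carbanion. The resulting 21 is hydrolysed on aqueous work-up to 4-tert-butoxy-2-hydroxy-6-methoxybenzaldehyde F1.
- Ester 17 is saponified (LiOH, THF–H2O, then mild acidification) to 2-(5-methoxy-2,2-dimethylchroman-6-yl)acetic acid F2.
- Perkin–Oglialoro condensation of the two (Ac2O, Et3N, 110 °C) then gives 23. The aryne still sets the ring A substitution pattern.

Step 3.
- Risk: deprotonation next to the tert-butoxy group instead of between carbamate and methoxyl, erosion of the tert-butyl ether by the silyl triflate, or anionic ortho-Fries migration on premature warming.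
- Fallback: it sets out from 2 and returns at 9, replacing coordination-controlled lithiation by sterically controlled electrophilic substitution.
- Amine-assisted ortho-bromination of the free phenol (NBS, cat. i-Pr2NH, CH2Cl2, −78 → 0 °C) should go to the only position not flanked by the tert-butoxy group. This gives 2-bromo-5-tert-butoxy-3-methoxyphenol F3.
- O-Silylation (HN(SiMe3)2, THF, reflux) gives (2-bromo-5-tert-butoxy-3-methoxyphenoxy)trimethylsilane F4.
- Bromine–lithium exchange (n-BuLi, THF, −78 °C) gives [4-tert-butoxy-2-methoxy-6-(trimethylsilyloxy)phenyl]lithium F5.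
- F5 undergoes retro-Brook O-to-C silyl migration to the lithium salt of 8, and PhNTf2 converts this to 9 in the same flask.

Step 1.
- Risk: over-alkylation of both hydroxyls, decay of the amide acetal to isobutene before it alkylates, or C-alkylation of the very nucleophilic ring.
- Fallback: it sets out from 1 and returns at 3, inverting the order of the two O-functionalisations so that the desymmetrisation rests on a clean addition reaction.
- Compound 1 is treated with one equivalent of i-PrNCO (cat. Et3N, THF, rt) to give 3-hydroxy-5-methoxyphenyl isopropylcarbamate F6, which is separated from diol and bis-carbamate.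
- The single remaining hydroxyl sits on a ring now deactivated by the carbamate. It is tert-butylated with excess isobutene (cat. CF3SO3H, CH2Cl2, −78 °C) to give 3.

Further compounds
F1 | step 10 | 4-tert-butoxy-2-hydroxy-6-methoxybenzaldehyde | COc1cc(OC(C)(C)C)cc(O)c1C=O
F2 | step 10 | 2-(5-methoxy-2,2-dimethylchroman-6-yl)acetic acid | OC(=O)Cc1ccc2OC(C)(C)CCc2c1OC
F3 | step 3 | 2-bromo-5-tert-butoxy-3-methoxyphenol | COc1cc(OC(C)(C)C)cc(O)c1Br
F4 | step 3 | (2-bromo-5-tert-butoxy-3-methoxyphenoxy)trimethylsilane | COc1cc(OC(C)(C)C)cc(O[Si](C)(C)C)c1Br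
F5 | step 3 | [4-tert-butoxy-2-methoxy-6-(trimethylsilyloxy)phenyl]lithium | COc1cc(OC(C)(C)C)cc(O[Si](C)(C)C)c1[Li]
F6 | step 1 | 3-hydroxy-5-methoxyphenyl isopropylcarbamate | COc1cc(O)cc(OC(=O)NC(C)C)c1
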